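**Retrosynthetic overview**

1. The strategy rests on the two benzylic methine carbons aryl–CH(CH3)–CH2 (C2 of each 6-methylhept-5-en-2-yl chain), both (S): one on ring A ortho to the phenol OH, one on ring B ortho to the diaryl ether oxygen.
2. Both are disconnected at the C–CH3 bond: a twofold copper-catalysed enantioselective SN2' methylation of bis-(E)-cinnamyl bromide 9 with two equivalents of MeMgBr gives the bis(but-3-en-2-yl) compound 11.
3. Each vinyl group of 11 is then extended by four carbons through 9-BBN hydroboration and B-alkyl Suzuki–Miyaura coupling with 1-bromo-2-methylprop-1-ene, and desilylation ends the route.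
4. Bromide 9 comes from a dialdehyde diaryl ether by silylation, double Horner–Wadsworth–Emmons olefination, ester reduction and bromination; the ether C–O bond is made by SNAr of 2,5-dihydroxy-4-methylbenzaldehyde on 2-fluoro-4-methylbenzaldehyde.
5. No ring is formed: ring A and ring B are bought as benzaldehydes and joined through oxygen in step 2.

Key step: step 7

Assumption: the (R,Rp) enantiomer of TaniaPhos, 1-[α-(dimethylamino)-2-(diphenylphosphino)benzyl]-2-(diphenylphosphino)ferrocene, is taken as the one that gives the (S) sense with (E)-aryl allyl bromides; a trial on cinnamyl bromide settles this, and the mirror-image ligand is used if the sense is opposite.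

**Route**

Step 1
Reactants: 1 2,5-dimethoxy-4-methylbenzaldehyde
Product: 2 2,5-dihydroxy-4-methylbenzaldehyde
Conditions: BBr3 (3 equiv), CH2Cl2, −78 °C → rt; then H2O
Reagents that add atoms: none
Why: Aryl methyl ether cleavage with BBr3 (Lewis acid complexation, then bromide attack on each methyl group) should free both phenols, the formyl group being only complexed and released again on aqueous work-up.

Step 2
Reactants: 2 2,5-dihydroxy-4-methylbenzaldehyde; 3 2-fluoro-4-methylbenzaldehyde
Product: 4 5-(2-formyl-5-methylphenoxy)-2-hydroxy-4-methylbenzaldehyde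
Conditions: K2CO3 (2.5 equiv), DMF, 90 °C, argon; 3 (1.0 equiv)
Reagents that add atoms: none
Why: Nucleophilic aromatic substitution (SNAr) of the fluoride activated by its ortho formyl group should take place at O5 of 2 only, because the C2 oxygen is chelated to and conjugated with its own formyl group and is the much weaker nucleophile.

Step 3
Reactants: 4 5-(2-formyl-5-methylphenoxy)-2-hydroxy-4-methylbenzaldehyde
Product: 5 5-(2-formyl-5-methylphenoxy)-4-methyl-2-[tri(propan-2-yl)silyloxy]benzaldehyde
Conditions: i-Pr3SiCl, imidazole, DMAP (cat.), DMF, rt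
Reagents that add atoms: chlorotri(propan-2-yl)silane, CC(C)[Si](Cl)(C(C)C)C(C)C
Why: Silyl ether formation with imidazole as base and nucleophilic catalyst should cap the remaining phenol with a bulky group that withstands the carbanion, hydride and Grignard reagents of steps 4 to 7.

Step 4
Reactants: 5 the silylated dialdehyde; 6 triethyl phosphonoacetate (two equivalents are taken up, one per formyl group)
Product: 7 ethyl (E)-3-{2-[5-((E)-3-ethoxy-3-oxoprop-1-enyl)-2-methyl-4-(triisopropylsilyloxy)phenoxy]-4-methylphenyl}prop-2-enoate (bis-(E)-cinnamate)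
Conditions: 6 (2.4 equiv), NaH, THF, 0 °C → rt
Reagents that add atoms: triethyl phosphonoacetate (second equivalent of 6), CCOC(=O)CP(=O)(OCC)OCC
Why: A twofold Horner–Wadsworth–Emmons olefination with the stabilised phosphonate carbanion should convert both non-enolisable aryl aldehydes into (E)-cinnamates through the favoured anti oxaphosphetane.

Step 5
Reactants: 7 the bis-(E)-cinnamate
Product: 8 (E)-3-{2-[5-((E)-3-hydroxyprop-1-enyl)-2-methyl-4-(triisopropylsilyloxy)phenoxy]-4-methylphenyl}prop-2-en-1-ol (bis-(E)-cinnamyl alcohol)
Conditions: i-Bu2AlH (5 equiv), CH2Cl2, −78 °C; aq. potassium sodium tartrate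
Reagents that add atoms: none
Why: 1,2-Reduction of both conjugated esters by i-Bu2AlH should give the (E)-allylic alcohols without touching the alkenes or the aryl silyl ether at low temperature.

Step 6
Reactants: 8 the bis-(E)-cinnamyl alcohol
Product: 9 {2-[(E)-3-bromoprop-1-enyl]-4-{2-[(E)-3-bromoprop-1-enyl]-5-methylphenoxy}-5-methylphenoxy}tri(propan-2-yl)silane (bis-(E)-cinnamyl bromide)
Conditions: CBr4, PPh3, CH2Cl2, 0 °C; rapid filtration through deactivated silica, used at once
Reagents that add atoms: tetrabromomethane, BrC(Br)(Br)Br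
Why: The Appel reaction should displace each primary alkoxyphosphonium group by bromide under near-neutral conditions, which keeps the (E) geometry and the silyl ether.

Step 7
Reactants: 9 the bis-(E)-cinnamyl bromide; 10 methylmagnesium bromide (two equivalents are taken up, one methyl group per allyl unit)
Product: 11 {2-[(2S)-but-3-en-2-yl]-4-{2-[(2S)-but-3-en-2-yl]-5-methylphenoxy}-5-methylphenoxy}tri(propan-2-yl)silane
Conditions: CuBr·SMe2 (10 mol%), (R,Rp)-TaniaPhos (12 mol%), MeMgBr (3 M in Et2O, 2.6 equiv), CH2Cl2, −75 °C; 9 added slowly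
Reagents that add atoms: methylmagnesium bromide (second equivalent of 10), C[Mg]Br
Why: MeMgBr transfers methyl to the diphosphine-bound CuBr to give a chiral methylcopper species (monovalent copper) that binds each alkene and adds oxidatively at the carbon γ to bromide, anti to the leaving group, giving a σ-allyl trivalent copper intermediate whose fast reductive elimination forms the benzylic C–CH3 bond before isomerisation to the linear allyl isomer. The closest known reaction type is the copper-catalysed enantioselective SN2' alkylation of (E)-cinnamyl bromides with Grignard reagents to give branched 3-arylbut-1-enes, used here at two sites of one molecule with one equivalent of MeMgBr consumed at each. No ring is closed. Both new stereocentres are set by the chiral ligand on copper, which chooses the alkene face, and one ligand enantiomer meeting two alike (E)-aryl allyl units should give (S) at both. The step needs branched over linear regioselectivity, which the bromide leaving group, the non-coordinating solvent, the low temperature and the slow addition of 9 should secure, and it needs the two sites to react independently, which the ether oxygen between ring A and ring B ensures by keeping them apart. A wrong addition at one site then gives mainly a diastereomer and not the enantiomer, so the (S,S) compound should be enriched in enantiomeric purity after purification.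

Step 8
Reactants: 11 the (S,S)-bis(but-3-en-2-yl) silyl ether; 12 9-borabicyclo[3.3.1]nonane (9-BBN; two equivalents add, one per vinyl group); 13 1-bromo-2-methylprop-1-ene (two equivalents couple, one per alkylborane)
Product: 15 {5-methyl-2-[(2S)-6-methylhept-5-en-2-yl]-4-{5-methyl-2-[(2S)-6-methylhept-5-en-2-yl]phenoxy}phenoxy}tri(propan-2-yl)silane, via twofold B-alkyl-9-borabicyclo[3.3.1]nonane 14 (not isolated)
Conditions: 9-BBN (0.5 M in THF, 3 equiv), 0 °C → rt; then 13 (4 equiv), Pd(dppf)Cl2 (10 mol%), K3PO4 (3 M aq.), DMF, 50 °C
Reagents that add atoms: 1-bromo-2-methylprop-1-ene (second equivalent of 13), CC(C)=CBr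
Why: Anti-Markovnikov hydroboration of both terminal vinyl groups places boron on the terminal carbons without touching the benzylic stereocentres, and B-alkyl Suzuki–Miyaura coupling of the primary alkylboranes with the alkenyl bromide, under a wide-bite-angle diphosphine palladium catalyst that disfavours β-hydride elimination, should complete both side chains.

Step 9
Reactants: 15 the silyl ether of the target
Product: 16 5-methyl-2-[(2S)-6-methylhept-5-en-2-yl]-4-{5-methyl-2-[(2S)-6-methylhept-5-en-2-yl]phenoxy}phenol (CNP0354307.1)
Conditions: Bu4NF (1 M in THF, 1.2 equiv), THF, 0 °C; aq. work-up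
Reagents that add atoms: none
Why: Fluoride-mediated cleavage of the aryl silyl ether (Si–F bond formation) should free the phenol while the trisubstituted alkenes, the diaryl ether and both benzylic stereocentres stay untouched.

**Compound list**

1 | 2,5-dimethoxy-4-methylbenzaldehyde | O=Cc1cc(OC)c(C)cc1OC | starting material
2 | 2,5-dihydroxy-4-methylbenzaldehyde | O=Cc1cc(O)c(C)cc1O | intermediate
3 | 2-fluoro-4-methylbenzaldehyde | Cc1ccc(C=O)c(F)c1 | starting material
4 | 5-(2-formyl-5-methylphenoxy)-2-hydroxy-4-methylbenzaldehyde | O=Cc1cc(Oc2cc(C)ccc2C=O)c(C)cc1O | intermediate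
5 | 5-(2-formyl-5-methylphenoxy)-4-methyl-2-[tri(propan-2-yl)silyloxy]benzaldehyde | O=Cc1cc(Oc2cc(C)ccc2C=O)c(C)cc1O[Si](C(C)C)(C(C)C)C(C)C | intermediate
6 | triethyl phosphonoacetate | CCOC(=O)CP(=O)(OCC)OCC | starting material
7 | bis-(E)-cinnamate diethyl ester of the silylated diaryl ether | CCOC(=O)/C=C/c1cc(Oc2cc(C)ccc2/C=C/C(=O)OCC)c(C)cc1O[Si](C(C)C)(C(C)C)C(C)C | intermediate
8 | bis-(E)-cinnamyl alcohol of the silylated diaryl ether | OC/C=C/c1cc(Oc2cc(C)ccc2/C=C/CO)c(C)cc1O[Si](C(C)C)(C(C)C)C(C)C | intermediate
9 | bis-(E)-cinnamyl bromide of the silylated diaryl ether | BrC/C=C/c1cc(Oc2cc(C)ccc2/C=C/CBr)c(C)cc1O[Si](C(C)C)(C(C)C)C(C)C | intermediate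
10 | methylmagnesium bromide | C[Mg]Br | starting material
11 | (S,S)-bis(but-3-en-2-yl) diaryl ether, triisopropylsilyl protected | C=C[C@H](C)c1cc(Oc2cc(C)ccc2[C@@H](C)C=C)c(C)cc1O[Si](C(C)C)(C(C)C)C(C)C | intermediate
12 | 9-borabicyclo[3.3.1]nonane | B1C2CCCC1CCC2 | starting material
13 | 1-bromo-2-methylprop-1-ene | CC(C)=CBr | starting material
14 | twofold B-alkyl-9-borabicyclo[3.3.1]nonane from 11 (boron on each terminal carbon) | C1CCC2CCCC1B2CC[C@H](C)c1cc(Oc2cc(C)ccc2[C@@H](C)CCB2C3CCCC2CCC3)c(C)cc1O[Si](C(C)C)(C(C)C)C(C)C | intermediate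
15 | triisopropylsilyl ether of the target | CC(C)=CCC[C@H](C)c1cc(Oc2cc(C)ccc2[C@@H](C)CCC=C(C)C)c(C)cc1O[Si](C(C)C)(C(C)C)C(C)C | intermediate
16 | 5-methyl-2-[(2S)-6-methylhept-5-en-2-yl]-4-{5-methyl-2-[(2S)-6-methylhept-5-en-2-yl]phenoxy}phenol | CC(C)=CCC[C@H](C)c1cc(Oc2cc(C)ccc2[C@@H](C)CCC=C(C)C)c(C)cc1O | target

**Summary**

Total step count: 9. Longest linear sequence: 9 steps (1 to 16).

Steps most likely to fail:

Step 7. The risk is loss of branched selectivity through allyl isomerisation on copper before reductive elimination, poor face selectivity at the ortho-oxygenated aryl allyl units (above all next to the bulky silyloxy group), or an incomplete second substitution. The fallback sets the two centres by auxiliary control and sets out from dialdehyde 5. Knoevenagel–Doebner condensation with malonic acid (pyridine, piperidine, 90 °C, loss of carbon dioxide in the flask) should give the bis-(E)-cinnamic acid F1. Activation with pivaloyl chloride and Et3N, then (4S)-4-phenyloxazolidin-2-one and LiCl, should give the bis-(E)-N-cinnamoyl imide F2. MeMgBr with CuBr·SMe2 (THF/Me2S, −40 °C) adds methyl to each β-carbon anti to the 4-phenyl group of the magnesium-chelated s-cis imide, the face that gives (S), to furnish the bis-(3S)-3-arylbutanoyl imide F3. LiBH4 (THF, MeOH) removes the auxiliary reductively to give the (S,S)-diol F4. I2, PPh3 and imidazole give the (S,S)-diiodide F5. Coupling with 2-methylprop-1-enylmagnesium bromide under Li2CuCl4 catalysis (THF, −20 °C) then comes back to the route at 15, before step 9.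

Step 2. The risk is arylation at the chelated oxygen, a second arylation, or air oxidation of the electron-rich hydroquinone dianion at 90 °C. The fallback uses a phenol with one free hydroxyl and sets out from 3. SNAr with commercial 4-methoxy-2-methylphenol (K2CO3, DMF, 100 °C) should give 2-(4-methoxy-2-methylphenoxy)-4-methylbenzaldehyde F6. Rieche formylation (Cl2CHOMe, TiCl4, CH2Cl2, 0 °C) should enter ring A ortho to the methoxy group and para to the methyl group, while ring B is deactivated as its TiCl4-complexed aldehyde, to give 5-(2-formyl-5-methylphenoxy)-2-methoxy-4-methylbenzaldehyde F7. Chelation-assisted cleavage of the methyl ether ortho to formyl with BCl3 (CH2Cl2, −78 → 0 °C) comes back to the route at 4.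

Step 6. The risk is ionisation of the electron-rich allylic bromides during formation or purification, leading to allylic transposition, hydrolysis or oligomerisation before the key step. The fallback avoids the bromide and sets out from diol 8. Phosphorylation (ClP(O)(OEt)2, Et3N, DMAP, CH2Cl2, 0 °C) should give the chromatography-stable bis(diethyl phosphate) F8. Copper-catalysed enantioselective SN2' methylation of the aryl allylic phosphates with Me2Zn ((CuOTf)2·C6H6 with a chiral peptide-based Schiff-base ligand, THF, −15 °C) comes back to the route at 11.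

**Further compounds**

F1 | step 7 | bis-(E)-cinnamic acid of the silylated diaryl ether | OC(=O)/C=C/c1cc(Oc2cc(C)ccc2/C=C/C(O)=O)c(C)cc1O[Si](C(C)C)(C(C)C)C(C)C
F2 | step 7 | bis-(E)-N-cinnamoyl imide with (4S)-4-phenyloxazolidin-2-one | O=C(/C=C/c1cc(Oc2cc(C)ccc2/C=C/C(=O)N2[C@@H](c3ccccc3)COC2=O)c(C)cc1O[Si](C(C)C)(C(C)C)C(C)C)N1[C@@H](c2ccccc2)COC1=O
F3 | step 7 | bis-(3S)-3-arylbutanoyl imide with (4S)-4-phenyloxazolidin-2-one | O=C(C[C@H](C)c1cc(Oc2cc(C)ccc2[C@@H](C)CC(=O)N2[C@@H](c3ccccc3)COC2=O)c(C)cc1O[Si](C(C)C)(C(C)C)C(C)C)N1[C@@H](c2ccccc2)COC1=O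
F4 | step 7 | (S,S)-bis(4-hydroxybutan-2-yl) diaryl ether, triisopropylsilyl protected | OCC[C@H](C)c1cc(Oc2cc(C)ccc2[C@@H](C)CCO)c(C)cc1O[Si](C(C)C)(C(C)C)C(C)C
F5 | step 7 | (S,S)-bis(4-iodobutan-2-yl) diaryl ether, triisopropylsilyl protected | ICC[C@H](C)c1cc(Oc2cc(C)ccc2[C@@H](C)CCI)c(C)cc1O[Si](C(C)C)(C(C)C)C(C)C
F6 | step 2 | 2-(4-methoxy-2-methylphenoxy)-4-methylbenzaldehyde | COc1ccc(Oc2cc(C)ccc2C=O)c(C)c1
F7 | step 2 | 5-(2-formyl-5-methylphenoxy)-2-methoxy-4-methylbenzaldehyde | COc1cc(C)c(Oc2cc(C)ccc2C=O)cc1C=O
F8 | step 6 | bis(diethyl phosphate) of the bis-(E)-cinnamyl alcohol 8 | CCOP(=O)(OCC)OC/C=C/c1cc(Oc2cc(C)ccc2/C=C/COP(=O)(OCC)OCC)c(C)cc1O[Si](C(C)C)(C(C)C)C(C)C
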